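**Plan**
- Numbering used below: ring A = C1–C5 and C10 (C1=C10 alkene, C4 = CMe2, C5 = ring-fusion CH); ring B = C5–C10 (C8 = CHMe, C9 = quaternary C); side chain C11–C18 (C13 and C16 = dioxane carbons, C17 = CHMe, C18 = CO2H).
- Retrosynthesis: C18 oxidation level; dioxane O–C13 bond (6-endo peroxymercuration of an E alkene) and C16–OO bond (SN2); C12–C13 (Negishi coupling of a decalin iodide with a vinyl iodide); C9–C11 (Johnson–Claisen, which also places C1=C10); then C1–C2 and C4–C5 together (double ene annulation of acrolein onto a ring-B methylenecyclohexane).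
- Forward: ring B ketone → exocyclic C1=C10 methylene → ring A in one operation → C4 gem-dimethyl → C1 oxidation, reduction, Claisen (quaternary C9, C1=C10) → C11–C12 iodide → coupling with the C13–C18 fragment → 1,2-dioxane → acid.
- Enabling feature: the 1,1-disubstituted C1=C10 alkene on ring B has two different allylic hydrogens, C5–H2 (taken in the first ene reaction) and the single C9–H (delivered in the second).
- Stereochemistry: C8 from a copper-catalysed asymmetric conjugate addition; C9–H from kinetic protonation, relayed to C5 by the suprafacial ene step; C1–OH from reagent-controlled reduction, relayed to quaternary C9 by the Claisen rearrangement; C16/C17 from an Evans syn aldol (C16 then inverted by SN2); C13 from the E alkene geometry in a chair-like ring closure.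

Key step: step 3

Remark: 1, 5, 18 and 22 are taken as commercial; 2-methoxyprop-2-yl hydroperoxide and the formaldehyde sulfonylhydrazone are each made in one known step from commercial materials. Nothing in this route has been run; the selectivities given are expectations.

**Route**

Step 1
Reactants: 1 2-methylcyclohex-2-en-1-one
Product: 3 (2R,3R)-2,3-dimethylcyclohexan-1-one, via dimethylaluminium enolate 2 (not isolated)
Conditions: Me3Al, Cu(O2CC4H3S) (2 mol%), chiral phosphoramidite ligand (enantiomer giving 3R), Et2O, −30 °C; then MeOH, −78 °C, aq. NH4Cl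
Reagents that add atoms: trimethylaluminium, C[Al](C)C
Why: Copper-catalysed asymmetric conjugate addition sets ring carbon 3 (later C8) under ligand control, and kinetic protonation of enolate 2 anti to the pseudoaxial new methyl should give mainly the cis ketone, which fixes the C9–H needed in step 3.

Step 2
Reactants: 3 (2R,3R)-2,3-dimethylcyclohexan-1-one
Product: 4 (1R,2R)-1,2-dimethyl-3-methylidenecyclohexane
Conditions: Zn, CH2Br2, TiCl4, THF/CH2Cl2, 0 → 25 °C
Reagents that add atoms: dibromomethane, BrCBr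
Why: Takai–Lombardo methylenation is non-basic, so the epimerisable centre next to the carbonyl is kept while the ketone becomes the exocyclic C1=C10 alkene.

Step 3
Reactants: 4 (1R,2R)-1,2-dimethyl-3-methylidenecyclohexane; 5 prop-2-enal (acrolein)
Product: 7 (1S,6R,8aR)-5,6-dimethyl-1,2,3,4,6,7,8,8a-octahydronaphthalen-1-ol, via ene adduct aldehyde 6 (not isolated)
Conditions: Me2AlCl (2.2 equiv), CH2Cl2, −78 → 25 °C
Reagents that add atoms: none
Why: Me2AlCl-complexed acrolein first undergoes an intermolecular ene reaction at the exocyclic CH2 (new C1–C2 bond, hydrogen taken from C5H2, alkene moved to C5=C10) to give aldehyde 6, whose aluminium complex then closes ring A by an intramolecular type 2 carbonyl-ene reaction (new C4–C5 bond, the C9 hydrogen passes to oxygen, alkene moved to C9=C10). The closest known reaction type is the Lewis-acid-promoted sequential ene annulation of alkylidenecycloalkanes with enals (Snider annulation). Ring A is the only ring closed, and it closes endo to the C5=C10 alkene through a chair-like bicyclic transition state. C5 is controlled by the suprafacial ene step: the carbonyl carbon must bond to the face of C5 from which the single C9–H is delivered, so the C9 centre set in step 1 acts as a traceless relay; the C4 carbinol centre comes from the same transition state and is removed in step 4. The step needs hydrogen abstraction from C5 and not from C9 in the first ene reaction, which the axial C9 methyl of 4 (allylic 1,3-strain) should secure by holding C9–H in the alkene plane, and it needs the 1,1-disubstituted alkene to react before the trisubstituted one formed from it, which their relative ene reactivity secures.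

Step 4
Reactants: 7 (1S,6R,8aR)-5,6-dimethyl-1,2,3,4,6,7,8,8a-octahydronaphthalen-1-ol
Product: 8 (6R,8aR)-5,6-dimethyl-3,4,6,7,8,8a-hexahydronaphthalen-1(2H)-one
Conditions: Dess–Martin periodinane, NaHCO3, CH2Cl2, 0 °C
Reagents that add atoms: none
Why: Dess–Martin oxidation under buffered, non-basic conditions should leave the α-stereocentre at the ring fusion (C5) and the β,γ-alkene in place.

Step 5
Reactants: 8 (6R,8aR)-5,6-dimethyl-3,4,6,7,8,8a-hexahydronaphthalen-1(2H)-one
Product: 9 (6R,8aS)-5,6-dimethyl-1-methylidene-1,2,3,4,6,7,8,8a-octahydronaphthalene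
Conditions: Cp2TiMe2, toluene, 65 °C
Reagents that add atoms: dimethyltitanocene, C[Ti](C)(C1C=CC=C1)C1C=CC=C1
Why: Petasis methylenation olefinates enolisable ketones without base, so epimerisation at C5 and conjugation of the alkene are avoided.

Step 6
Reactants: 9 (6R,8aS)-5,6-dimethyl-1-methylidene-1,2,3,4,6,7,8,8a-octahydronaphthalene
Product: 11 (2R,4aS)-1,2,5,5-tetramethyl-2,3,4,4a,5,6,7,8-octahydronaphthalene, via sulfonylhydrazide adduct 10 (not isolated)
Conditions: Fe(acac)3, PhSiH3, formaldehyde 2,4,6-trimethylbenzenesulfonylhydrazone, THF/MeOH, 25 °C; then MeOH, 60 °C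
Reagents that add atoms: formaldehyde 2,4,6-trimethylbenzenesulfonylhydrazone, C=NNS(=O)(=O)c1c(C)cc(C)cc1C
Why: Iron-hydride hydrogen-atom transfer to the 1,1-disubstituted alkene (Baran hydromethylation) gives the tertiary C4 radical, which adds to the hydrazone, and adduct 10 loses sulfinate and N2 on warming to leave the second C4 methyl, while the tetrasubstituted alkene is too hindered to react.

Step 7
Reactants: 11 (2R,4aS)-1,2,5,5-tetramethyl-2,3,4,4a,5,6,7,8-octahydronaphthalene
Product: 12 (4aS,7R)-4,4,7,8-tetramethyl-3,4,4a,5,6,7-hexahydronaphthalen-1(2H)-one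
Conditions: CrO3, 3,5-dimethylpyrazole, CH2Cl2, −20 °C
Reagents that add atoms: chromium trioxide, O=[Cr](=O)=O
Why: Chromium trioxide–dimethylpyrazole allylic oxidation should convert the only allylic methylene (C1) of the tetrasubstituted alkene into the enone, the other allylic positions being methine or methyl.

Step 8
Reactants: 12 (4aS,7R)-4,4,7,8-tetramethyl-3,4,4a,5,6,7-hexahydronaphthalen-1(2H)-one
Product: 13 (1S,4aS,7R)-4,4,7,8-tetramethyl-1,2,3,4,4a,5,6,7-octahydronaphthalen-1-ol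
Conditions: LiBH(sBu)3, THF, −78 °C
Reagents that add atoms: none
Why: 1,2-Reduction by the bulky hydride from the equatorial direction should give the pseudoaxial C1 alcohol (OH cis to the C5 hydrogen), which also avoids allylic 1,3-strain with the C9 methyl.

Step 9
Reactants: 13 (1S,4aS,7R)-4,4,7,8-tetramethyl-1,2,3,4,4a,5,6,7-octahydronaphthalen-1-ol
Product: 15 ethyl [(1R,2R,4aS)-1,2,5,5-tetramethyl-1,2,3,4,4a,5,6,7-octahydronaphthalen-1-yl]acetate, via ketene acetal 14 (not isolated)
Conditions: CH3C(OEt)3, EtCO2H (cat.), xylene, 140 °C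
Reagents that add atoms: triethyl orthoacetate, CC(OCC)(OCC)OCC
Why: Johnson–Claisen rearrangement of 14 is suprafacial, so the new C9–C11 bond forms on the face that carried the C1 oxygen, giving quaternary C9 (methyl trans to the C8 methyl) and moving the alkene to C1=C10.

Step 10
Reactants: 15 ethyl [(1R,2R,4aS)-1,2,5,5-tetramethyl-1,2,3,4,4a,5,6,7-octahydronaphthalen-1-yl]acetate
Product: 16 2-[(1R,2R,4aS)-1,2,5,5-tetramethyl-1,2,3,4,4a,5,6,7-octahydronaphthalen-1-yl]ethan-1-ol
Conditions: LiAlH4, Et2O, 0 °C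
Reagents that add atoms: none
Why: Hydride reduction of the ester to the primary alcohol, with the isolated trisubstituted alkene inert.

Step 11
Reactants: 16 2-[(1R,2R,4aS)-1,2,5,5-tetramethyl-1,2,3,4,4a,5,6,7-octahydronaphthalen-1-yl]ethan-1-ol
Product: 17 (1R,2R,4aS)-1-(2-iodoethyl)-1,2,5,5-tetramethyl-1,2,3,4,4a,5,6,7-octahydronaphthalene
Conditions: I2, PPh3, imidazole, CH2Cl2, 0 → 25 °C
Reagents that add atoms: iodine, II
Why: Appel-type iodination by SN2 at the unhindered primary carbon C12.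

Step 12
Reactants: 18 pent-3-yn-1-ol
Product: 20 (3E)-4-iodopent-3-en-1-ol, via alkenylzirconocene 19 (not isolated)
Conditions: Cp2Zr(H)Cl (2.5 equiv), THF, 25 → 40 °C; then I2, −78 → 0 °C
Reagents that add atoms: iodine, II
Why: syn-Hydrozirconation of the internal alkyne places zirconium on the less hindered methyl-bearing carbon under equilibrating conditions, and iodinolysis with retention gives the E vinyl iodide (C13=C14).

Step 13
Reactants: 20 (3E)-4-iodopent-3-en-1-ol
Product: 21 (3E)-4-iodopent-3-enal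
Conditions: Dess–Martin periodinane, NaHCO3, CH2Cl2, 0 °C; used crude
Reagents that add atoms: none
Why: Mild oxidation to the β,γ-unsaturated aldehyde, used at once to avoid isomerisation into conjugation.

Step 14
Reactants: 21 (3E)-4-iodopent-3-enal; 22 (4S)-4-benzyl-3-propanoyl-1,3-oxazolidin-2-one
Product: 24 (4S)-4-benzyl-3-[(2S,3R,5E)-3-hydroxy-6-iodo-2-methylhept-5-enoyl]-1,3-oxazolidin-2-one, via boron enolate 23 (not isolated)
Conditions: Bu2BOTf, iPr2NEt, CH2Cl2, −78 → 0 °C; then 21, −78 → 0 °C; pH 7 buffer, MeOH, H2O2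
Reagents that add atoms: none
Why: Evans syn aldol reaction, in which the Z boron enolate 23 reacts through a Zimmerman–Traxler chair on the face opposite the benzyl group and so sets C17 and C16 under auxiliary control.

Step 15
Reactants: 24 (4S)-4-benzyl-3-[(2S,3R,5E)-3-hydroxy-6-iodo-2-methylhept-5-enoyl]-1,3-oxazolidin-2-one
Product: 25 (2R,3R,5E)-6-iodo-2-methylhept-5-ene-1,3-diol
Conditions: LiBH4, MeOH (1 equiv), Et2O, 0 °C
Reagents that add atoms: none
Why: Reductive removal of the auxiliary gives the 1,3-diol without touching the vinyl iodide or the stereocentres.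

Step 16
Reactants: 25 (2R,3R,5E)-6-iodo-2-methylhept-5-ene-1,3-diol
Product: 26 (2R,3R,5E)-1-[(tert-butyldiphenylsilyl)oxy]-6-iodo-2-methylhept-5-en-3-ol
Conditions: tBuPh2SiCl, imidazole, CH2Cl2, 0 °C
Reagents that add atoms: tert-butyl(chloro)diphenylsilane, CC(C)(C)[Si](Cl)(c1ccccc1)c1ccccc1
Why: The bulky silyl chloride silylates the primary hydroxyl (C18) selectively over the secondary one.

Step 17
Reactants: 26 (2R,3R,5E)-1-[(tert-butyldiphenylsilyl)oxy]-6-iodo-2-methylhept-5-en-3-ol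
Product: 27 (2R,3R,5E)-1-[(tert-butyldiphenylsilyl)oxy]-6-iodo-2-methylhept-5-en-3-yl methanesulfonate
Conditions: MsCl, Et3N, CH2Cl2, −10 °C
Reagents that add atoms: methanesulfonyl chloride, CS(=O)(=O)Cl
Why: Mesylation of the C16 alcohol with retention provides the leaving group for the later inversion.

Step 18
Reactants: 17 (1R,2R,4aS)-1-(2-iodoethyl)-1,2,5,5-tetramethyl-1,2,3,4,4a,5,6,7-octahydronaphthalene; 27 (2R,3R,5E)-1-[(tert-butyldiphenylsilyl)oxy]-6-iodo-2-methylhept-5-en-3-yl methanesulfonate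
Product: 29 (2R,3R,5E)-1-[(tert-butyldiphenylsilyl)oxy]-2,6-dimethyl-8-[(1R,2R,4aS)-1,2,5,5-tetramethyl-1,2,3,4,4a,5,6,7-octahydronaphthalen-1-yl]oct-5-en-3-yl methanesulfonate, via alkylzinc iodide 28 (not isolated)
Conditions: 17, Zn, LiCl, THF, 40 °C; then 27, Pd(OAc)2 (2 mol%), SPhos (4 mol%), THF, 25 °C
Reagents that add atoms: none
Why: Negishi sp3–sp2 cross-coupling forms C12–C13 with retention of the E geometry, and the secondary mesylate should be inert to the alkylzinc and to palladium at room temperature.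

Step 19
Reactants: 29 (2R,3R,5E)-1-[(tert-butyldiphenylsilyl)oxy]-2,6-dimethyl-8-[(1R,2R,4aS)-1,2,5,5-tetramethyl-1,2,3,4,4a,5,6,7-octahydronaphthalen-1-yl]oct-5-en-3-yl methanesulfonate
Product: 31 tert-butyl{[(2R,3S,5E)-3-hydroperoxy-2,6-dimethyl-8-[(1R,2R,4aS)-1,2,5,5-tetramethyl-1,2,3,4,4a,5,6,7-octahydronaphthalen-1-yl]oct-5-en-1-yl]oxy}diphenylsilane, via peroxyketal 30 (not isolated)
Conditions: 2-methoxyprop-2-yl hydroperoxide, CsOH·H2O, DMF, 0 → 25 °C; then AcOH/THF/H2O, 25 °C
Reagents that add atoms: 2-methoxyprop-2-yl hydroperoxide, COC(C)(C)OO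
Why: SN2 displacement of the secondary mesylate by the caesium salt of the protected hydroperoxide (Dussault hydroperoxide synthesis) inverts C16, and mild acid then removes the ketal from 30.

Step 20
Reactants: 31 tert-butyl{[(2R,3S,5E)-3-hydroperoxy-2,6-dimethyl-8-[(1R,2R,4aS)-1,2,5,5-tetramethyl-1,2,3,4,4a,5,6,7-octahydronaphthalen-1-yl]oct-5-en-1-yl]oxy}diphenylsilane
Product: 33 tert-butyl{(2R)-2-[(3S,6R)-6-methyl-6-{2-[(1R,2R,4aS)-1,2,5,5-tetramethyl-1,2,3,4,4a,5,6,7-octahydronaphthalen-1-yl]ethyl}-1,2-dioxan-3-yl]propoxy}diphenylsilane, via organomercury acetate 32 (not isolated)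
Conditions: Hg(OAc)2, CH2Cl2, 0 °C; then NaBH4, aq. NaOH, 0 °C
Reagents that add atoms: none
Why: Cycloperoxymercuration, in which the hydroperoxide attacks the mercurinium ion at tertiary C13 (Markovnikov, 6-endo) through a chair with the C16 substituent equatorial while the E alkene forces the C13 methyl axial, should set C13 with its methyl cis to the C16 substituent, and NaBH4 then replaces mercury in 32 by hydrogen.

Step 21
Reactants: 33 tert-butyl{(2R)-2-[(3S,6R)-6-methyl-6-{2-[(1R,2R,4aS)-1,2,5,5-tetramethyl-1,2,3,4,4a,5,6,7-octahydronaphthalen-1-yl]ethyl}-1,2-dioxan-3-yl]propoxy}diphenylsilane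
Product: 34 (2R)-2-[(3S,6R)-6-methyl-6-{2-[(1R,2R,4aS)-1,2,5,5-tetramethyl-1,2,3,4,4a,5,6,7-octahydronaphthalen-1-yl]ethyl}-1,2-dioxan-3-yl]propan-1-ol
Conditions: Bu4NF, AcOH, THF, 0 → 25 °C
Reagents that add atoms: none
Why: Fluoride cleavage of the silyl ether, buffered with acetic acid to protect the base-sensitive 1,2-dioxane.

Step 22
Reactants: 34 (2R)-2-[(3S,6R)-6-methyl-6-{2-[(1R,2R,4aS)-1,2,5,5-tetramethyl-1,2,3,4,4a,5,6,7-octahydronaphthalen-1-yl]ethyl}-1,2-dioxan-3-yl]propan-1-ol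
Product: 35 Mycaperoxide H
Conditions: TEMPO (20 mol%), PhI(OAc)2 (2.2 equiv), MeCN/H2O, 25 °C
Reagents that add atoms: water, O
Why: TEMPO/PhI(OAc)2 oxidation in wet acetonitrile takes the primary alcohol through the aldehyde hydrate to the acid under near-neutral conditions that should spare the peroxide, the alkene and the α-stereocentre C17.

**Compound list**

1 | 2-methylcyclohex-2-en-1-one | CC1=CCCCC1=O | starting material
2 | dimethylaluminium (3R)-2,3-dimethylcyclohex-1-en-1-olate | C[Al](C)OC1=C(C)[C@H](C)CCC1 | intermediate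
3 | (2R,3R)-2,3-dimethylcyclohexan-1-one (cis) | O=C1[C@H](C)[C@H](C)CCC1 | intermediate
4 | (1R,2R)-1,2-dimethyl-3-methylidenecyclohexane (cis) | C=C1[C@H](C)[C@H](C)CCC1 | intermediate
5 | prop-2-enal (acrolein) | C=CC=O | starting material
6 | 4-[(5R,6R)-5,6-dimethylcyclohex-1-en-1-yl]butanal | O=CCCCC1=CCC[C@@H](C)[C@H]1C | intermediate
7 | (1S,6R,8aR)-5,6-dimethyl-1,2,3,4,6,7,8,8a-octahydronaphthalen-1-ol | O[C@H]1CCCC2=C(C)[C@H](C)CC[C@@H]12 | intermediate
8 | (6R,8aR)-5,6-dimethyl-3,4,6,7,8,8a-hexahydronaphthalen-1(2H)-one | O=C1CCCC2=C(C)[C@H](C)CC[C@@H]12 | intermediate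
9 | (6R,8aS)-5,6-dimethyl-1-methylidene-1,2,3,4,6,7,8,8a-octahydronaphthalene | C=C1CCCC2=C(C)[C@H](C)CC[C@@H]12 | intermediate
10 | N'-{[(6R,8aR)-1,5,6-trimethyl-1,2,3,4,6,7,8,8a-octahydronaphthalen-1-yl]methyl}-2,4,6-trimethylbenzenesulfonohydrazide (either configuration at C1) | Cc1cc(C)c(c(C)c1)S(=O)(=O)NNCC1(C)CCCC2=C(C)[C@H](C)CC[C@@H]12 | intermediate
11 | (2R,4aS)-1,2,5,5-tetramethyl-2,3,4,4a,5,6,7,8-octahydronaphthalene | CC1(C)CCCC2=C(C)[C@H](C)CC[C@@H]12 | intermediate
12 | (4aS,7R)-4,4,7,8-tetramethyl-3,4,4a,5,6,7-hexahydronaphthalen-1(2H)-one | CC1(C)CCC(=O)C2=C(C)[C@H](C)CC[C@@H]12 | intermediate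
13 | (1S,4aS,7R)-4,4,7,8-tetramethyl-1,2,3,4,4a,5,6,7-octahydronaphthalen-1-ol | CC1(C)CC[C@H](O)C2=C(C)[C@H](C)CC[C@@H]12 | intermediate
14 | (1S,4aS,7R)-1-[(1-ethoxyethenyl)oxy]-4,4,7,8-tetramethyl-1,2,3,4,4a,5,6,7-octahydronaphthalene | CC1(C)CC[C@H](OC(=C)OCC)C2=C(C)[C@H](C)CC[C@@H]12 | intermediate
15 | ethyl [(1R,2R,4aS)-1,2,5,5-tetramethyl-1,2,3,4,4a,5,6,7-octahydronaphthalen-1-yl]acetate | CCOC(=O)C[C@@]1(C)C2=CCCC(C)(C)[C@@H]2CC[C@H]1C | intermediate
16 | 2-[(1R,2R,4aS)-1,2,5,5-tetramethyl-1,2,3,4,4a,5,6,7-octahydronaphthalen-1-yl]ethan-1-ol | OCC[C@@]1(C)C2=CCCC(C)(C)[C@@H]2CC[C@H]1C | intermediate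
17 | (1R,2R,4aS)-1-(2-iodoethyl)-1,2,5,5-tetramethyl-1,2,3,4,4a,5,6,7-octahydronaphthalene | ICC[C@@]1(C)C2=CCCC(C)(C)[C@@H]2CC[C@H]1C | intermediate
18 | pent-3-yn-1-ol | CC#CCCO | starting material
19 | chlorido[(2E)-5-(chloridozirconocenyloxy)pent-2-en-2-yl]zirconocene | C(/C=C(\C)[Zr](Cl)(C1C=CC=C1)C1C=CC=C1)CO[Zr](Cl)(C1C=CC=C1)C1C=CC=C1 | intermediate
20 | (3E)-4-iodopent-3-en-1-ol | OCC/C=C(\C)I | intermediate
21 | (3E)-4-iodopent-3-enal | O=CC/C=C(\C)I | intermediate
22 | (4S)-4-benzyl-3-propanoyl-1,3-oxazolidin-2-one | CCC(=O)N1[C@@H](Cc2ccccc2)COC1=O | starting material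
23 | (Z)-dibutylboron enolate of 22 | C/C=C(\OB(CCCC)CCCC)N1[C@@H](Cc2ccccc2)COC1=O | intermediate
24 | (4S)-4-benzyl-3-[(2S,3R,5E)-3-hydroxy-6-iodo-2-methylhept-5-enoyl]-1,3-oxazolidin-2-one | C[C@H](C(=O)N1[C@@H](Cc2ccccc2)COC1=O)[C@H](O)C/C=C(\C)I | intermediate
25 | (2R,3R,5E)-6-iodo-2-methylhept-5-ene-1,3-diol | C[C@H](CO)[C@H](O)C/C=C(\C)I | intermediate
26 | (2R,3R,5E)-1-[(tert-butyldiphenylsilyl)oxy]-6-iodo-2-methylhept-5-en-3-ol | C[C@H](CO[Si](c1ccccc1)(c1ccccc1)C(C)(C)C)[C@H](O)C/C=C(\C)I | intermediate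
27 | (2R,3R,5E)-1-[(tert-butyldiphenylsilyl)oxy]-6-iodo-2-methylhept-5-en-3-yl methanesulfonate | C[C@H](CO[Si](c1ccccc1)(c1ccccc1)C(C)(C)C)[C@H](OS(C)(=O)=O)C/C=C(\C)I | intermediate
28 | {2-[(1R,2R,4aS)-1,2,5,5-tetramethyl-1,2,3,4,4a,5,6,7-octahydronaphthalen-1-yl]ethyl}zinc iodide | I[Zn]CC[C@@]1(C)C2=CCCC(C)(C)[C@@H]2CC[C@H]1C | intermediate
29 | (2R,3R,5E)-1-[(tert-butyldiphenylsilyl)oxy]-2,6-dimethyl-8-[(1R,2R,4aS)-1,2,5,5-tetramethyl-1,2,3,4,4a,5,6,7-octahydronaphthalen-1-yl]oct-5-en-3-yl methanesulfonate | C[C@H](CO[Si](c1ccccc1)(c1ccccc1)C(C)(C)C)[C@H](OS(C)(=O)=O)C/C=C(\C)CC[C@@]2(C)C3=CCCC(C)(C)[C@@H]3CC[C@H]2C | intermediate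
30 | tert-butyl{[(2R,3S,5E)-3-[(2-methoxypropan-2-yl)peroxy]-2,6-dimethyl-8-[(1R,2R,4aS)-1,2,5,5-tetramethyl-1,2,3,4,4a,5,6,7-octahydronaphthalen-1-yl]oct-5-en-1-yl]oxy}diphenylsilane | C[C@H](CO[Si](c1ccccc1)(c1ccccc1)C(C)(C)C)[C@@H](OOC(C)(C)OC)C/C=C(\C)CC[C@@]2(C)C3=CCCC(C)(C)[C@@H]3CC[C@H]2C | intermediate
31 | tert-butyl{[(2R,3S,5E)-3-hydroperoxy-2,6-dimethyl-8-[(1R,2R,4aS)-1,2,5,5-tetramethyl-1,2,3,4,4a,5,6,7-octahydronaphthalen-1-yl]oct-5-en-1-yl]oxy}diphenylsilane | C[C@H](CO[Si](c1ccccc1)(c1ccccc1)C(C)(C)C)[C@@H](OO)C/C=C(\C)CC[C@@]2(C)C3=CCCC(C)(C)[C@@H]3CC[C@H]2C | intermediate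
32 | acetoxymercurio derivative of 33 at dioxane C5 (HgOAc cis to the C6 methyl) | C[C@H](CO[Si](c4ccccc4)(c5ccccc5)C(C)(C)C)[C@@H]1C[C@H]([Hg]OC(C)=O)[C@@](C)(CC[C@@]2(C)C3=CCCC(C)(C)[C@@H]3CC[C@H]2C)OO1 | intermediate
33 | tert-butyl{(2R)-2-[(3S,6R)-6-methyl-6-{2-[(1R,2R,4aS)-1,2,5,5-tetramethyl-1,2,3,4,4a,5,6,7-octahydronaphthalen-1-yl]ethyl}-1,2-dioxan-3-yl]propoxy}diphenylsilane | C[C@H](CO[Si](c4ccccc4)(c5ccccc5)C(C)(C)C)[C@@H]1CC[C@@](C)(CC[C@@]2(C)C3=CCCC(C)(C)[C@@H]3CC[C@H]2C)OO1 | intermediate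
34 | (2R)-2-[(3S,6R)-6-methyl-6-{2-[(1R,2R,4aS)-1,2,5,5-tetramethyl-1,2,3,4,4a,5,6,7-octahydronaphthalen-1-yl]ethyl}-1,2-dioxan-3-yl]propan-1-ol | C[C@H](CO)[C@@H]1CC[C@@](C)(CC[C@@]2(C)C3=CCCC(C)(C)[C@@H]3CC[C@H]2C)OO1 | intermediate
35 | Mycaperoxide H, (2S)-2-[(3S,6R)-6-methyl-6-{2-[(1R,2R,4aS)-1,2,5,5-tetramethyl-1,2,3,4,4a,5,6,7-octahydronaphthalen-1-yl]ethyl}-1,2-dioxan-3-yl]propanoic acid | C[C@H](C(=O)O)[C@@H]1CC[C@@](C)(CC[C@@]2(C)C3=CCCC(C)(C)[C@@H]3CC[C@H]2C)OO1 | target

**Counts**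

Total step count: 22. Longest linear sequence: 16 steps (steps 1–11, then 18–22); the fragment 27 takes 6 steps (12–17).

**Steps most likely to fail**

Step 3. The second ene reaction may run stepwise (Prins-type) from the lower face, or the first ene reaction may abstract the C9 hydrogen; either would lose the hydrogen relay and give poor facial selectivity at C5. Acrolein may also polymerise under the Lewis acid. Fallback, from ketone 3: CeCl3-promoted addition of (4-methylpent-3-en-1-yl)magnesium bromide gives (2R,3R)-2,3-dimethyl-1-(4-methylpent-3-en-1-yl)cyclohexan-1-ol F1. Formic acid (or SnCl4) then dehydrates the carbinol to the C5=C10 cyclohexene and protonates the side-chain alkene. The tertiary C4 cation should close ring A at C5 anti to the pseudoaxial C9 methyl, with loss of the C9 proton, giving hydrocarbon 11 directly. This is a Grignard addition followed by a cation–olefin cyclisation in place of the ene annulation; steps 2–6 are bypassed.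

Step 19. E2 elimination of the mesylate toward the allylic C15 hydrogens, or slow substitution at the β-branched secondary carbon, may outrun the SN2 reaction. Fallback, from mesylate 29, reversing the roles of the two peroxide carbons: Mukaiyama–Isayama hydroperoxysilylation (Co(acac)2, O2, Et3SiH) of the less hindered side-chain alkene gives the tertiary silyl peroxide (2R,3R)-1-[(tert-butyldiphenylsilyl)oxy]-2,6-dimethyl-8-[(1R,2R,4aS)-1,2,5,5-tetramethyl-1,2,3,4,4a,5,6,7-octahydronaphthalen-1-yl]-6-[(triethylsilyl)peroxy]octan-3-yl methanesulfonate F2. Bu4NF frees the hydroperoxide (2R,3R)-1-[(tert-butyldiphenylsilyl)oxy]-6-hydroperoxy-2,6-dimethyl-8-[(1R,2R,4aS)-1,2,5,5-tetramethyl-1,2,3,4,4a,5,6,7-octahydronaphthalen-1-yl]octan-3-yl methanesulfonate F3. Cs2CO3 then closes the ring by intramolecular SN2 at C16 with inversion, giving 33. The radical peroxidation is not selective at C13, so 33 would have to be separated from its C13 epimer by chromatography; steps 19 and 20 are bypassed.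

Step 20. Attack of the hydroperoxide at C14 (five-membered ring) instead of C13, ring closure through a chair with the C16 substituent axial (poor selectivity at C13), or loss of the O–O bond by epoxide formation from the β-peroxy radical during demercuration. Fallback, from hydroperoxide 31: a Brønsted-acid-catalysed closure (camphorsulfonic acid or Amberlyst 15, CH2Cl2) by Markovnikov protonation of the C13=C14 alkene and capture of the tertiary cation by the hydroperoxide gives 33 in one polar step, with no mercury and no radical; the C13 configuration then rests only on the chair preference, so the ratio is expected to be lower.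

**Further compounds**

F1 | step 3 | (2R,3R)-2,3-dimethyl-1-(4-methylpent-3-en-1-yl)cyclohexan-1-ol (either configuration at C1) | CC(C)=CCCC1(O)CCC[C@@H](C)[C@H]1C
F2 | step 19 | (2R,3R)-1-[(tert-butyldiphenylsilyl)oxy]-2,6-dimethyl-8-[(1R,2R,4aS)-1,2,5,5-tetramethyl-1,2,3,4,4a,5,6,7-octahydronaphthalen-1-yl]-6-[(triethylsilyl)peroxy]octan-3-yl methanesulfonate (both C6 epimers) | C[C@H](CO[Si](c1ccccc1)(c1ccccc1)C(C)(C)C)[C@H](OS(C)(=O)=O)CCC(C)(OO[Si](CC)(CC)CC)CC[C@@]2(C)C3=CCCC(C)(C)[C@@H]3CC[C@H]2C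
F3 | step 19 | (2R,3R)-1-[(tert-butyldiphenylsilyl)oxy]-6-hydroperoxy-2,6-dimethyl-8-[(1R,2R,4aS)-1,2,5,5-tetramethyl-1,2,3,4,4a,5,6,7-octahydronaphthalen-1-yl]octan-3-yl methanesulfonate (both C6 epimers) | C[C@H](CO[Si](c1ccccc1)(c1ccccc1)C(C)(C)C)[C@H](OS(C)(=O)=O)CCC(C)(OO)CC[C@@]2(C)C3=CCCC(C)(C)[C@@H]3CC[C@H]2C
F0 | step 20 | none | none
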